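## Retrosynthetic overview

1. Glaucolide K ⇒ last-step outer-face epoxidation of C4=C5 and acylation of O13 and O8. The butenolide (ring C: O–C6–C7=C11–C12) comes from an intramolecular Horner–Wadsworth–Emmons closure of a C6 phosphonoester onto a C7 ketone. The C1 acetate and C10–H come from hydroboration of C1=C10 followed by Mitsunobu inversion.
2. Ten-membered carbocycle (ring A) ⇒ anionic oxy-Cope ring expansion with enolate triflation in the same flask. C2–C3 is formed while the C5–C10 bond of a cyclohexane (ring B, atoms C5–C10) is broken.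
3. Enabling feature: C2–C3 is the central bond of the six-atom chain C10–C1–C2–C3–C4–C5 of the ten-membered ring, and its end C5 carries oxygen (the later epoxide oxygen). Read backwards this is a 3-oxido-1,5-diene (vinyl C1=C2 on C10, isopropenyl C3=C4 on C5) whose C5–C10 bond closes a six-membered ring through C6–C9.
4. Ring B ⇒ Ferrier carbocyclization of methyl α-D-glucopyranoside. Sugar C4, C3, C2 become C6, C7, C8 with the absolute configuration of the target at C6 and C8. The C10 quaternary centre comes from Stille vinylation and reductive methylation, the C5 carbinol from chelation-controlled isopropenyl addition.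
5. Ring order: pyranose → cyclohexane (ring B) → cyclodecadiene (ring A) → butenolide (ring C) → oxirane.

Key step: step 13

Remark on names: carbocyclic compounds carry the germacrane numbering of the target (ring C1–C10, C14 on C10, C15 on C4, lactone carbons C11–C13). α is the face of O6 and O8, β the face of C14 and C15. PMBO = 4-methoxybenzyloxy, TESO = triethylsilyloxy, TBSO = tert-butyldimethylsilyloxy, TBDPSO = tert-butyldiphenylsilyloxy, Tf = trifluoromethanesulfonyl. Compounds 25–30 are mixtures at the phosphonate carbon, a centre that disappears in step 24.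

## Route

Step 1
Reactants: 1 methyl α-D-glucopyranoside
Product: 2 methyl 4,6-O-[(R)-4-methoxybenzylidene]-α-D-glucopyranoside
Conditions: 4-MeOC6H4CH(OMe)2, CSA (cat.), DMF, 60 °C, reduced pressure
Reagents that add atoms: 4-methoxybenzaldehyde dimethyl acetal COc1ccc(C(OC)OC)cc1
Why: Acid-catalysed transacetalization under thermodynamic control should form the trans-fused 1,3-dioxane on O4/O6 with the aryl group equatorial, which fixes the R acetal carbon and leaves only O2 and O3 free.

Step 2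
Reactants: 2 methyl 4,6-O-[(R)-4-methoxybenzylidene]-α-D-glucopyranoside
Product: 3 methyl 2-O-TBS-4,6-O-[(R)-4-methoxybenzylidene]-α-D-glucopyranoside
Conditions: TBSCl, imidazole, DMF, 0 → 25 °C
Reagents that add atoms: tert-butyldimethylsilyl chloride CC(C)(C)[Si](C)(C)Cl
Why: Regioselective silylation, in which the 2-OH of a 4,6-O-arylidene α-glucoside (activated by the cis anomeric oxygen) is expected to react in preference to the 3-OH.

Step 3
Reactants: 3 methyl 2-O-TBS-4,6-O-[(R)-4-methoxybenzylidene]-α-D-glucopyranoside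
Product: 4 methyl 2-O-TBS-3-O-TES-4,6-O-[(R)-4-methoxybenzylidene]-α-D-glucopyranoside
Conditions: TESOTf, 2,6-lutidine, CH2Cl2, −78 → 0 °C
Reagents that add atoms: triethylsilyl trifluoromethanesulfonate CC[Si](CC)(CC)OS(=O)(=O)C(F)(F)F
Why: Silyl triflate silylation of the remaining hindered secondary hydroxyl gives an O3 group that can later be removed in the presence of TBS.

Step 4
Reactants: 4 methyl 2-O-TBS-3-O-TES-4,6-O-[(R)-4-methoxybenzylidene]-α-D-glucopyranoside
Product: 5 methyl 2-O-TBS-3-O-TES-4-O-PMB-α-D-glucopyranoside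
Conditions: i-Bu2AlH, CH2Cl2/toluene, −78 → 0 °C; aq. potassium sodium tartrate
Reagents that add atoms: none
Why: Reductive opening of the 4-methoxybenzylidene acetal, in which the aluminium hydride complexes the less hindered O6 and delivers hydride to the acetal carbon, so that the PMB ether stays on O4 and the primary 6-OH is set free.

Step 5
Reactants: 5 methyl 2-O-TBS-3-O-TES-4-O-PMB-α-D-glucopyranoside
Product: 6 methyl 6-deoxy-6-iodo-2-O-TBS-3-O-TES-4-O-PMB-α-D-glucopyranoside
Conditions: I2, PPh3, imidazole, toluene, 70 °C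
Reagents that add atoms: iodine II
Why: Appel-type iodination of the only free (primary) alcohol through its alkoxyphosphonium iodide.

Step 6
Reactants: 6 methyl 6-deoxy-6-iodo-2-O-TBS-3-O-TES-4-O-PMB-α-D-glucopyranoside
Product: 7 methyl 6-deoxy-2-O-TBS-3-O-TES-4-O-PMB-α-D-xylo-hex-5-enopyranoside
Conditions: KOt-Bu, THF, 0 → 25 °C
Reagents that add atoms: none
Why: E2 dehydrohalogenation of the primary iodide with the C5 hydrogen should give the exocyclic enol ether needed for the carbocyclization.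

Step 7
Reactants: 7 methyl 6-deoxy-2-O-TBS-3-O-TES-4-O-PMB-α-D-xylo-hex-5-enopyranoside
Product: 8 (6α,7β,8α,9α)-9-hydroxy-6-PMBO-7-TESO-8-TBSO-cyclohexan-5-one
Conditions: Hg(OCOCF3)2 (cat.), acetone/H2O, 25 °C
Reagents that add atoms: water O
Why: Ferrier carbocyclization, in which oxymercuration of the enol ether, loss of methanol from the hemiacetal and intramolecular aldol addition of the mercury enolate (sugar C6) to the C1 aldehyde give the cyclohexanone whose ring atoms are C5–C10 of the target, the new carbinol centre (expected mainly cis to the neighbouring silyloxy group) being removed in step 8.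

Step 8
Reactants: 8 (6α,7β,8α,9α)-9-hydroxy-6-PMBO-7-TESO-8-TBSO-cyclohexan-5-one
Product: 10 (6α,7β,8α)-6-PMBO-7-TESO-8-TBSO-cyclohex-9-en-5-one, via mesylate 9 (not isolated)
Conditions: MsCl, Et3N, CH2Cl2, 0 → 25 °C
Reagents that add atoms: none
Why: Mesylation followed by E1cB elimination of the β-mesyloxy ketone should give the conjugated enone without touching the three oxygen-bearing stereocentres.

Step 9
Reactants: 10 (6α,7β,8α)-6-PMBO-7-TESO-8-TBSO-cyclohex-9-en-5-one
Product: 11 (6α,7β,8α)-10-iodo-6-PMBO-7-TESO-8-TBSO-cyclohex-9-en-5-one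
Conditions: I2, pyridine, CH2Cl2, 0 → 25 °C
Reagents that add atoms: iodine II
Why: α-Iodination of the enone (conjugate addition of pyridine, iodination of the enolate, elimination) puts a coupling handle on C10.

Step 10
Reactants: 11 (6α,7β,8α)-10-iodo-6-PMBO-7-TESO-8-TBSO-cyclohex-9-en-5-one
Product: 12 (6α,7β,8α)-6-PMBO-7-TESO-8-TBSO-10-vinylcyclohex-9-en-5-one
Conditions: CH2=CHSnBu3, Pd2(dba)3 (cat.), AsPh3, NMP, 25 °C
Reagents that add atoms: tributyl(vinyl)stannane C=C[Sn](CCCC)(CCCC)CCCC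
Why: Stille coupling of the 2-iodoenone with a vinylstannane under zerovalent palladium catalysis installs C1 and C2, the cross-conjugated dienone being used directly because it is prone to dimerize.

Step 11
Reactants: 12 (6α,7β,8α)-6-PMBO-7-TESO-8-TBSO-10-vinylcyclohex-9-en-5-one
Product: 14 (6α,7β,8α)-10β-methyl-10α-vinyl-6-PMBO-7-TESO-8-TBSO-cyclohexan-5-one, via lithium dienolate 13 (not isolated)
Conditions: LiBH(s-Bu)3, THF, −78 °C; then MeI, −78 → 0 °C
Reagents that add atoms: iodomethane CI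
Why: Conjugate reduction with enolate alkylation (reductive alkylation), in which hydride adds to C9 and the regiodefined dienolate is methylated at C10 along the axial vector of the half-chair that keeps the three oxygen substituents equatorial, which should place C14 axial on the β-face and the vinyl group equatorial on the α-face (a minor C10 epimer is to be removed by chromatography).

Step 12
Reactants: 14 (6α,7β,8α)-10β-methyl-10α-vinyl-6-PMBO-7-TESO-8-TBSO-cyclohexan-5-one
Product: 15 (6α,7β,8α)-5β-isopropenyl-10β-methyl-10α-vinyl-6-PMBO-7-TESO-8-TBSO-cyclohexan-5α-ol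
Conditions: CH2=C(CH3)MgBr, MgBr2·OEt2, CH2Cl2/THF, −78 → 0 °C
Reagents that add atoms: isopropenylmagnesium bromide CC(=C)[Mg]Br
Why: Chelation-controlled Grignard addition (Cram chelate), in which magnesium bridges the carbonyl and the equatorial O6 ether and the nucleophile enters anti to O6 from the side of the axial C6 hydrogen, so that the isopropenyl group should become equatorial (β), the hydroxyl axial (α) and the two alkenyl groups trans-diequatorial.

Step 13
Reactants: 15 (6α,7β,8α)-5β-isopropenyl-10β-methyl-10α-vinyl-6-PMBO-7-TESO-8-TBSO-cyclohexan-5α-ol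
Product: 18 (1(10)E,4Z)-4,10-dimethyl-6α-PMBO-7β-TESO-8α-TBSO-cyclodeca-1(10),4-dien-5-yl triflate, via potassium alkoxide 16 (not isolated), via potassium enolate 17 (not isolated)
Conditions: KH, 18-crown-6, THF, 0 → 25 °C; then PhNTf2, −78 → 0 °C
Reagents that add atoms: N-phenylbis(trifluoromethanesulfonimide) O=S(=O)(N(c1ccccc1)S(=O)(=O)C(F)(F)F)C(F)(F)F
Why: KH with 18-crown-6 turns 15 into the naked tertiary alkoxide 16, whose 3-oxido-1,5-diene (C3=C4–C5(O−)–C10–C1=C2) should undergo the alkoxide-accelerated [3,3] shift (anionic oxy-Cope rearrangement), forming C2–C3 as C5–C10 breaks, and the resulting potassium enolate 17 is trapped on oxygen by PhNTf2 before it can equilibrate. The closest known reaction is the anionic oxy-Cope ring expansion of trans-1,2-dialkenylcyclohexanols to (E)-cyclodec-5-enones with capture of the enolate in the same flask. The ten-membered ring is closed in the mode of a four-atom sigmatropic ring enlargement through a concerted suprafacial chair transition state, the cyclohexane being opened in the same event. No new stereocentre arises, and the stereo-elements are the two new trisubstituted double bonds: with both alkenyl groups equatorial, the ring bonds C5–C6 and C10–C9 are pseudo-equatorial in the chair, which gives the (E)-C1=C10 olefin and the enolate (hence the triflate) with C3 and C6 trans across C4=C5, while C6 and C8 pass through unchanged. The step needs chair over boat selectivity, O- over C-triflation and no scrambling of the enolate, and these are secured by the trans-diequatorial alkenyl groups with all three ring oxygens equatorial (set in steps 11 and 12), by the hard potassium enolate and by trapping at low temperature. The product should be delivered in the crown conformation with C14 and C15 on the β-face, which is the basis of the later face-selective additions.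

Step 14
Reactants: 18 (1(10)E,4Z)-4,10-dimethyl-6α-PMBO-7β-TESO-8α-TBSO-cyclodeca-1(10),4-dien-5-yl triflate
Product: 20 (4Z)-1β-hydroxy-4,10β-dimethyl-6α-PMBO-7β-TESO-8α-TBSO-cyclodec-4-en-5-yl triflate, via alkylborane 19 (not isolated)
Conditions: BH3·THF, THF, 0 → 25 °C; then 30% H2O2, aq. NaOAc, 0 °C
Reagents that add atoms: hydrogen peroxide OO
Why: Hydroboration–oxidation, in which the electron-rich C1=C10 bond reacts while the electron-poor enol triflate does not, boron goes to the less substituted C1, and syn addition to the exposed outer face of the crown conformer should give 10α-H (C14 β) and, after oxidation with retention, the 1β-alcohol.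

Step 15
Reactants: 20 (4Z)-1β-hydroxy-4,10β-dimethyl-6α-PMBO-7β-TESO-8α-TBSO-cyclodec-4-en-5-yl triflate
Product: 21 (4Z)-1α-acetoxy-4,10β-dimethyl-6α-PMBO-7β-TESO-8α-TBSO-cyclodec-4-en-5-yl triflate
Conditions: PPh3, DIAD, AcOH, toluene, 0 → 25 °C
Reagents that add atoms: acetic acid CC(=O)O
Why: Mitsunobu esterification, in which SN2 displacement of the alkoxyphosphonium ion by acetate inverts C1 and should give the 1α-acetate of the target directly.

Step 16
Reactants: 21 (4Z)-1α-acetoxy-4,10β-dimethyl-6α-PMBO-7β-TESO-8α-TBSO-cyclodec-4-en-5-yl triflate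
Product: 22 (4E)-1α-acetoxy-4,10β-dimethyl-6α-PMBO-7β-TESO-8α-TBSO-cyclodec-4-ene
Conditions: Pd(OAc)2 (cat.), PPh3, Bu3N, HCO2H, DMF, 60 °C
Reagents that add atoms: none
Why: Palladium-catalysed formate reduction of the enol triflate (oxidative addition to zerovalent palladium, decarboxylation of formate, reductive elimination) replaces OTf by H with retention of the double-bond geometry and should give the (E)-C4=C5 olefin.

Step 17
Reactants: 22 (4E)-1α-acetoxy-4,10β-dimethyl-6α-PMBO-7β-TESO-8α-TBSO-cyclodec-4-ene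
Product: 23 (4E)-1α-acetoxy-4,10β-dimethyl-7β-TESO-8α-TBSO-cyclodec-4-en-6α-ol
Conditions: DDQ, CH2Cl2/pH 7 buffer, 0 °C
Reagents that add atoms: none
Why: Oxidative cleavage of the PMB ether through its benzylic oxocarbenium ion frees the allylic 6-OH and should leave the silyl ethers, the acetate and the trisubstituted olefin untouched.

Step 18
Reactants: 24 benzyl 2-(diethoxyphosphoryl)acetate
Product: 25 benzyl 2-(diethoxyphosphoryl)-3-hydroxypropanoate
Conditions: (CH2O)n, piperidine (cat.), THF, 60 °C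
Reagents that add atoms: formaldehyde (from paraformaldehyde) C=O
Why: Amine-catalysed aldol-type hydroxymethylation of the phosphonoacetate with one equivalent of formaldehyde provides C13 at the alcohol oxidation level.

Step 19
Reactants: 25 benzyl 2-(diethoxyphosphoryl)-3-hydroxypropanoate
Product: 26 benzyl 3-TBDPSO-2-(diethoxyphosphoryl)propanoate
Conditions: TBDPSCl, imidazole, DMF, 0 → 25 °C
Reagents that add atoms: tert-butyldiphenylsilyl chloride CC(C)(C)[Si](Cl)(c1ccccc1)c1ccccc1
Why: Silylation of the primary alcohol with a group that should survive the later selective cleavage of the triethylsilyl ether.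

Step 20
Reactants: 26 benzyl 3-TBDPSO-2-(diethoxyphosphoryl)propanoate
Product: 27 3-TBDPSO-2-(diethoxyphosphoryl)propanoic acid
Conditions: H2, Pd/C (palladium on carbon), EtOAc, 25 °C
Reagents that add atoms: none
Why: Hydrogenolysis of the benzyl ester gives the free acid without basic conditions that could eliminate the β-silyloxy group.

Step 21
Reactants: 23 (4E)-1α-acetoxy-4,10β-dimethyl-7β-TESO-8α-TBSO-cyclodec-4-en-6α-ol; 27 3-TBDPSO-2-(diethoxyphosphoryl)propanoic acid
Product: 28 6α-O-[3-TBDPSO-2-(diethoxyphosphoryl)propanoyl] ester of 23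
Conditions: DCC, DMAP (cat.), CH2Cl2, 0 → 25 °C
Reagents that add atoms: none
Why: Steglich esterification acylates the only free hydroxyl (O6) and brings the phosphonate next to C7.

Step 22
Reactants: 28 6α-O-[3-TBDPSO-2-(diethoxyphosphoryl)propanoyl] ester of 23
Product: 29 (4E)-1α-acetoxy-6α-[3-TBDPSO-2-(diethoxyphosphoryl)propanoyloxy]-4,10β-dimethyl-8α-TBSO-cyclodec-4-en-7β-ol
Conditions: HF·pyridine, pyridine, THF, 0 °C
Reagents that add atoms: none
Why: Selective desilylation, since the triethylsilyl ether is cleaved much faster by buffered HF than the secondary TBS and the primary TBDPS ether.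

Step 23
Reactants: 29 (4E)-1α-acetoxy-6α-[3-TBDPSO-2-(diethoxyphosphoryl)propanoyloxy]-4,10β-dimethyl-8α-TBSO-cyclodec-4-en-7β-ol
Product: 30 (4E)-1α-acetoxy-6α-[3-TBDPSO-2-(diethoxyphosphoryl)propanoyloxy]-4,10β-dimethyl-8α-TBSO-cyclodec-4-en-7-one
Conditions: Dess–Martin periodinane, NaHCO3, CH2Cl2, 0 → 25 °C
Reagents that add atoms: none
Why: Dess–Martin oxidation of the secondary 7-OH under buffered, non-basic conditions should give the C7 ketone without epimerizing C6 or C8.

Step 24
Reactants: 30 (4E)-1α-acetoxy-6α-[3-TBDPSO-2-(diethoxyphosphoryl)propanoyloxy]-4,10β-dimethyl-8α-TBSO-cyclodec-4-en-7-one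
Product: 31 1α-acetoxy-8α-TBSO-13-TBDPSO-germacra-4E,7(11)-dien-12,6α-olide
Conditions: LiCl, DBU, MeCN, 0 → 25 °C
Reagents that add atoms: none
Why: Intramolecular Horner–Wadsworth–Emmons reaction under Masamune–Roush conditions, in which the phosphonate carbanion adds to the C7 ketone in a five-membered ring closure and loss of diethyl phosphate gives the tetrasubstituted C7=C11 butenolide, the mild base being expected to leave C6 and C8 untouched.

Step 25
Reactants: 31 1α-acetoxy-8α-TBSO-13-TBDPSO-germacra-4E,7(11)-dien-12,6α-olide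
Product: 32 1α-acetoxy-8α,13-dihydroxygermacra-4E,7(11)-dien-12,6α-olide
Conditions: HF·pyridine, THF, 0 → 25 °C
Reagents that add atoms: none
Why: Fluoride-mediated desilylation under acidic, non-basic conditions removes both remaining silyl groups without deprotonating the γ-position (C6) of the butenolide.

Step 26
Reactants: 32 1α-acetoxy-8α,13-dihydroxygermacra-4E,7(11)-dien-12,6α-olide
Product: 33 1α,13-diacetoxy-8α-hydroxygermacra-4E,7(11)-dien-12,6α-olide
Conditions: AcCl, 2,4,6-collidine, CH2Cl2, −78 °C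
Reagents that add atoms: acetyl chloride CC(=O)Cl
Why: Chemoselective acylation, since the primary allylic 13-OH should react far faster than the hindered secondary 8-OH with acetyl chloride and a hindered pyridine base at low temperature.

Step 27
Reactants: 33 1α,13-diacetoxy-8α-hydroxygermacra-4E,7(11)-dien-12,6α-olide
Product: 34 1α,13-diacetoxy-8α-methacryloyloxygermacra-4E,7(11)-dien-12,6α-olide
Conditions: methacrylic anhydride, DMAP (cat.), Et3N, CH2Cl2, 0 → 25 °C
Reagents that add atoms: methacrylic anhydride CC(=C)C(=O)OC(=O)C(C)=C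
Why: DMAP-catalysed acylation of the remaining secondary 8-OH proceeds with retention at C8.

Step 28
Reactants: 34 1α,13-diacetoxy-8α-methacryloyloxygermacra-4E,7(11)-dien-12,6α-olide
Product: 35 glaucolide K
Conditions: mCPBA, NaHCO3, CH2Cl2, 0 °C
Reagents that add atoms: 3-chloroperbenzoic acid OOC(=O)c1cccc(Cl)c1
Why: Prilezhaev epoxidation, in which the trisubstituted C4=C5 bond is the only electron-rich alkene (butenolide and methacrylate are electron-poor) and concerted syn transfer of oxygen to its outer face, the face of the C6 oxygen when H6 eclipses the double bond to avoid allylic 1,3-strain with C15, should give the 4α,5β-epoxide (4R,5R).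

## Compound list

1 | methyl α-D-glucopyranoside | CO[C@@H]1[C@H](O)[C@@H](O)[C@H](O)[C@@H](CO)O1 | starting material
2 | methyl 4,6-O-[(R)-4-methoxybenzylidene]-α-D-glucopyranoside | CO[C@@H]1[C@H](O)[C@@H](O)[C@@H]2O[C@H](c3ccc(OC)cc3)OC[C@H]2O1 | intermediate
3 | methyl 2-O-TBS-4,6-O-[(R)-4-methoxybenzylidene]-α-D-glucopyranoside | CO[C@@H]1[C@H](O[Si](C)(C)C(C)(C)C)[C@@H](O)[C@@H]2O[C@H](c3ccc(OC)cc3)OC[C@H]2O1 | intermediate
4 | methyl 2-O-TBS-3-O-TES-4,6-O-[(R)-4-methoxybenzylidene]-α-D-glucopyranoside | CO[C@@H]1[C@H](O[Si](C)(C)C(C)(C)C)[C@@H](O[Si](CC)(CC)CC)[C@@H]2O[C@H](c3ccc(OC)cc3)OC[C@H]2O1 | intermediate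
5 | methyl 2-O-TBS-3-O-TES-4-O-PMB-α-D-glucopyranoside | CO[C@@H]1[C@H](O[Si](C)(C)C(C)(C)C)[C@@H](O[Si](CC)(CC)CC)[C@H](OCc2ccc(OC)cc2)[C@@H](CO)O1 | intermediate
6 | methyl 6-deoxy-6-iodo-2-O-TBS-3-O-TES-4-O-PMB-α-D-glucopyranoside | CO[C@@H]1[C@H](O[Si](C)(C)C(C)(C)C)[C@@H](O[Si](CC)(CC)CC)[C@H](OCc2ccc(OC)cc2)[C@@H](CI)O1 | intermediate
7 | methyl 6-deoxy-2-O-TBS-3-O-TES-4-O-PMB-α-D-xylo-hex-5-enopyranoside | CO[C@@H]1[C@H](O[Si](C)(C)C(C)(C)C)[C@@H](O[Si](CC)(CC)CC)[C@H](OCc2ccc(OC)cc2)C(=C)O1 | intermediate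
8 | (6α,7β,8α,9α)-9-hydroxy-6-PMBO-7-TESO-8-TBSO-cyclohexan-5-one (ring atoms C5–C10; major carbinol epimer) | O[C@@H]1[C@H](O[Si](C)(C)C(C)(C)C)[C@@H](O[Si](CC)(CC)CC)[C@H](OCc2ccc(OC)cc2)C(=O)C1 | intermediate
9 | 9-O-methanesulfonate of 8 | CS(=O)(=O)O[C@@H]1[C@H](O[Si](C)(C)C(C)(C)C)[C@@H](O[Si](CC)(CC)CC)[C@H](OCc2ccc(OC)cc2)C(=O)C1 | intermediate
10 | (6α,7β,8α)-6-PMBO-7-TESO-8-TBSO-cyclohex-9-en-5-one | O=C1C=C[C@H](O[Si](C)(C)C(C)(C)C)[C@@H](O[Si](CC)(CC)CC)[C@@H]1OCc1ccc(OC)cc1 | intermediate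
11 | (6α,7β,8α)-10-iodo-6-PMBO-7-TESO-8-TBSO-cyclohex-9-en-5-one | O=C1C(I)=C[C@H](O[Si](C)(C)C(C)(C)C)[C@@H](O[Si](CC)(CC)CC)[C@@H]1OCc1ccc(OC)cc1 | intermediate
12 | (6α,7β,8α)-6-PMBO-7-TESO-8-TBSO-10-vinylcyclohex-9-en-5-one | O=C1C(C=C)=C[C@H](O[Si](C)(C)C(C)(C)C)[C@@H](O[Si](CC)(CC)CC)[C@@H]1OCc1ccc(OC)cc1 | intermediate
13 | lithium dienolate (O–C5=C10–C1=C2) formed from 12 by hydride addition at C9 | [Li+].[O-]C1=C(C=C)C[C@H](O[Si](C)(C)C(C)(C)C)[C@@H](O[Si](CC)(CC)CC)[C@@H]1OCc1ccc(OC)cc1 | intermediate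
14 | (6α,7β,8α)-10β-methyl-10α-vinyl-6-PMBO-7-TESO-8-TBSO-cyclohexan-5-one | O=C1[C@](C)(C=C)C[C@H](O[Si](C)(C)C(C)(C)C)[C@@H](O[Si](CC)(CC)CC)[C@@H]1OCc1ccc(OC)cc1 | intermediate
15 | (6α,7β,8α)-5β-isopropenyl-10β-methyl-10α-vinyl-6-PMBO-7-TESO-8-TBSO-cyclohexan-5α-ol | CC(=C)[C@@]1(O)[C@](C)(C=C)C[C@H](O[Si](C)(C)C(C)(C)C)[C@@H](O[Si](CC)(CC)CC)[C@@H]1OCc1ccc(OC)cc1 | intermediate
16 | potassium alkoxide of 15 | [K+].CC(=C)[C@@]1([O-])[C@](C)(C=C)C[C@H](O[Si](C)(C)C(C)(C)C)[C@@H](O[Si](CC)(CC)CC)[C@@H]1OCc1ccc(OC)cc1 | intermediate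
17 | potassium (1(10)E,4Z)-4,10-dimethyl-6α-PMBO-7β-TESO-8α-TBSO-cyclodeca-1(10),4-dien-5-olate (C3 and C6 trans across C4=C5) | [K+].CC(C)(C)[Si](C)(C)O[C@H]1C/C(C)=C/CC/C(C)=C([O-])/[C@@H](OCc2ccc(OC)cc2)[C@@H]1O[Si](CC)(CC)CC | intermediate
18 | (1(10)E,4Z)-4,10-dimethyl-6α-PMBO-7β-TESO-8α-TBSO-cyclodeca-1(10),4-dien-5-yl triflate | CC(C)(C)[Si](C)(C)O[C@H]1C/C(C)=C/CC/C(C)=C(OS(=O)(=O)C(F)(F)F)/[C@@H](OCc2ccc(OC)cc2)[C@@H]1O[Si](CC)(CC)CC | intermediate
19 | 1β-boryl-10αH alkylborane from 18 | CC(C)(C)[Si](C)(C)O[C@H]1C[C@H](C)[C@H](B)CC/C(C)=C(OS(=O)(=O)C(F)(F)F)/[C@@H](OCc2ccc(OC)cc2)[C@@H]1O[Si](CC)(CC)CC | intermediate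
20 | (4Z)-1β-hydroxy-4,10β-dimethyl-6α-PMBO-7β-TESO-8α-TBSO-cyclodec-4-en-5-yl triflate | CC(C)(C)[Si](C)(C)O[C@H]1C[C@H](C)[C@H](O)CC/C(C)=C(OS(=O)(=O)C(F)(F)F)/[C@@H](OCc2ccc(OC)cc2)[C@@H]1O[Si](CC)(CC)CC | intermediate
21 | (4Z)-1α-acetoxy-4,10β-dimethyl-6α-PMBO-7β-TESO-8α-TBSO-cyclodec-4-en-5-yl triflate | CC(C)(C)[Si](C)(C)O[C@H]1C[C@H](C)[C@@H](OC(C)=O)CC/C(C)=C(OS(=O)(=O)C(F)(F)F)/[C@@H](OCc2ccc(OC)cc2)[C@@H]1O[Si](CC)(CC)CC | intermediate
22 | (4E)-1α-acetoxy-4,10β-dimethyl-6α-PMBO-7β-TESO-8α-TBSO-cyclodec-4-ene | CC(C)(C)[Si](C)(C)O[C@H]1C[C@H](C)[C@@H](OC(C)=O)CC/C(C)=C/[C@@H](OCc2ccc(OC)cc2)[C@@H]1O[Si](CC)(CC)CC | intermediate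
23 | (4E)-1α-acetoxy-4,10β-dimethyl-7β-TESO-8α-TBSO-cyclodec-4-en-6α-ol | CC(C)(C)[Si](C)(C)O[C@H]1C[C@H](C)[C@@H](OC(C)=O)CC/C(C)=C/[C@@H](O)[C@@H]1O[Si](CC)(CC)CC | intermediate
24 | benzyl 2-(diethoxyphosphoryl)acetate | CCOP(=O)(OCC)CC(=O)OCc1ccccc1 | starting material
25 | benzyl 2-(diethoxyphosphoryl)-3-hydroxypropanoate (racemic) | CCOP(=O)(OCC)C(CO)C(=O)OCc1ccccc1 | intermediate
26 | benzyl 3-TBDPSO-2-(diethoxyphosphoryl)propanoate (racemic) | CCOP(=O)(OCC)C(CO[Si](c1ccccc1)(c1ccccc1)C(C)(C)C)C(=O)OCc1ccccc1 | intermediate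
27 | 3-TBDPSO-2-(diethoxyphosphoryl)propanoic acid (racemic) | CCOP(=O)(OCC)C(CO[Si](c1ccccc1)(c1ccccc1)C(C)(C)C)C(=O)O | intermediate
28 | 6α-O-[3-TBDPSO-2-(diethoxyphosphoryl)propanoyl] ester of 23 | CC(C)(C)[Si](C)(C)O[C@H]1C[C@H](C)[C@@H](OC(C)=O)CC/C(C)=C/[C@@H](OC(=O)C(CO[Si](c2ccccc2)(c2ccccc2)C(C)(C)C)P(=O)(OCC)OCC)[C@@H]1O[Si](CC)(CC)CC | intermediate
29 | 7β-alcohol: (4E)-1α-acetoxy-6α-[3-TBDPSO-2-(diethoxyphosphoryl)propanoyloxy]-4,10β-dimethyl-8α-TBSO-cyclodec-4-en-7β-ol | CC(C)(C)[Si](C)(C)O[C@H]1C[C@H](C)[C@@H](OC(C)=O)CC/C(C)=C/[C@@H](OC(=O)C(CO[Si](c2ccccc2)(c2ccccc2)C(C)(C)C)P(=O)(OCC)OCC)[C@@H]1O | intermediate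
30 | 7-ketone: (4E)-1α-acetoxy-6α-[3-TBDPSO-2-(diethoxyphosphoryl)propanoyloxy]-4,10β-dimethyl-8α-TBSO-cyclodec-4-en-7-one | CC(C)(C)[Si](C)(C)O[C@H]1C[C@H](C)[C@@H](OC(C)=O)CC/C(C)=C/[C@@H](OC(=O)C(CO[Si](c2ccccc2)(c2ccccc2)C(C)(C)C)P(=O)(OCC)OCC)C1=O | intermediate
31 | 1α-acetoxy-8α-TBSO-13-TBDPSO-germacra-4E,7(11)-dien-12,6α-olide (10αH) | CC(C)(C)[Si](C)(C)O[C@H]1C[C@H](C)[C@@H](OC(C)=O)CC/C(C)=C/[C@H]2OC(=O)C(CO[Si](c3ccccc3)(c3ccccc3)C(C)(C)C)=C12 | intermediate
32 | 1α-acetoxy-8α,13-dihydroxygermacra-4E,7(11)-dien-12,6α-olide | O[C@H]1C[C@H](C)[C@@H](OC(C)=O)CC/C(C)=C/[C@H]2OC(=O)C(CO)=C12 | intermediate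
33 | 1α,13-diacetoxy-8α-hydroxygermacra-4E,7(11)-dien-12,6α-olide | O[C@H]1C[C@H](C)[C@@H](OC(C)=O)CC/C(C)=C/[C@H]2OC(=O)C(COC(C)=O)=C12 | intermediate
34 | 1α,13-diacetoxy-8α-methacryloyloxygermacra-4E,7(11)-dien-12,6α-olide | C=C(C)C(=O)O[C@H]1C[C@H](C)[C@@H](OC(C)=O)CC/C(C)=C/[C@H]2OC(=O)C(COC(C)=O)=C12 | intermediate
35 | glaucolide K | C=C(C)C(=O)O[C@H]1C[C@H](C)[C@@H](OC(C)=O)CC[C@@]2(C)O[C@@H]2[C@H]2OC(=O)C(COC(C)=O)=C12 | target

## Step count and risks

Total step count: 28. Longest linear sequence: 25 steps (steps 1–17 and 21–28, from 1). Steps 18–20 make acid 27.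

Steps most likely to fail:

Step 12. The process at risk is facial selectivity. The axial C14 methyl on C10 flanks the equatorial trajectory that chelation prefers, so axial attack may compete and give the cis-dialkenyl carbinol, which in step 13 would give a (Z)-C1=C10 olefin. The fallback sets out from 14 and replaces ether chelation by a covalently bound alkoxide. DDQ removes the PMB group to give the α-hydroxy ketone F1. Excess isopropenylmagnesium bromide first forms the magnesium alkoxide of O6, whose rigid five-membered chelate with the carbonyl should direct the second equivalent anti to O6, giving the cis-5,6-diol F2. Regioselective re-etherification of the secondary equatorial hydroxyl through the dibutylstannylene acetal (Bu2SnO; then PMBCl, CsF) returns to the route at 15.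

Step 13. The processes at risk are fragmentation or silyl migration of the naked alkoxide before the sigmatropic shift, and incomplete O-triflation of the hindered tetrasubstituted enolate. The fallback sets out from 15 and uses a neutral thermal rearrangement. Silylation of the tertiary hydroxyl (TMSOTf, Et3N) gives the trimethylsilyl ether F3. Heating in toluene in a sealed vessel at 180–200 °C should bring about the siloxy-Cope rearrangement through the same chair to the trimethylsilyl enol ether F4. Cleavage of F4 with MeLi in THF at 0 °C gives the lithium enolate regiospecifically, and trapping with PhNTf2 returns to the route at 18.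

Step 15. The process at risk is E2 elimination, or incomplete displacement, at the hindered C1 alkoxyphosphonium ion next to the C10 methine. The fallback sets out from 20 and inverts C1 by oxidation and reduction. Dess–Martin oxidation gives the C1 ketone F5. Reduction with LiBH(s-Bu)3 at −78 °C, with hydride delivered to the same exposed outer face that borane used, should give the 1α-alcohol F6. Acetylation (Ac2O, DMAP, pyridine) returns to the route at 21.

Further compounds
F1 | step 12 | (6α,7β,8α)-6-hydroxy-10β-methyl-10α-vinyl-7-TESO-8-TBSO-cyclohexan-5-one | O=C1[C@](C)(C=C)C[C@H](O[Si](C)(C)C(C)(C)C)[C@@H](O[Si](CC)(CC)CC)[C@@H]1O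
F2 | step 12 | (6α,7β,8α)-5β-isopropenyl-10β-methyl-10α-vinyl-7-TESO-8-TBSO-cyclohexane-5α,6α-diol | CC(=C)[C@@]1(O)[C@](C)(C=C)C[C@H](O[Si](C)(C)C(C)(C)C)[C@@H](O[Si](CC)(CC)CC)[C@@H]1O
F3 | step 13 | 5-O-trimethylsilyl ether of 15 | CC(=C)[C@@]1(O[Si](C)(C)C)[C@](C)(C=C)C[C@H](O[Si](C)(C)C(C)(C)C)[C@@H](O[Si](CC)(CC)CC)[C@@H]1OCc1ccc(OC)cc1
F4 | step 13 | (1(10)E,4Z)-4,10-dimethyl-6α-PMBO-7β-TESO-8α-TBSO-5-(trimethylsilyloxy)cyclodeca-1(10),4-diene | CC(C)(C)[Si](C)(C)O[C@H]1C/C(C)=C/CC/C(C)=C(O[Si](C)(C)C)/[C@@H](OCc2ccc(OC)cc2)[C@@H]1O[Si](CC)(CC)CC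
F5 | step 15 | (4Z)-4,10β-dimethyl-1-oxo-6α-PMBO-7β-TESO-8α-TBSO-cyclodec-4-en-5-yl triflate | CC(C)(C)[Si](C)(C)O[C@H]1C[C@H](C)C(=O)CC/C(C)=C(OS(=O)(=O)C(F)(F)F)/[C@@H](OCc2ccc(OC)cc2)[C@@H]1O[Si](CC)(CC)CC
F6 | step 15 | (4Z)-1α-hydroxy-4,10β-dimethyl-6α-PMBO-7β-TESO-8α-TBSO-cyclodec-4-en-5-yl triflate | CC(C)(C)[Si](C)(C)O[C@H]1C[C@H](C)[C@@H](O)CC/C(C)=C(OS(=O)(=O)C(F)(F)F)/[C@@H](OCc2ccc(OC)cc2)[C@@H]1O[Si](CC)(CC)CC
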